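## Structural features

The target is a cembranolide: a 14-membered carbocycle (C1–C14) with methyls C18, C19 and C20 on C4, C8 and C12 and E-trisubstituted olefins at C3=C4 and C12=C13. An α-methylene-γ-butyrolactone is fused to the C1–C2 bond (ring atoms O, C2, C1, C15, C16; exocyclic C15=C17). An O–O bridge joins C8 and C11, so that C8–C9–C10–C11–O–O is a 1,2-dioxane; C7 carries an acetate. The five stereocentres form two clusters. C1/C2 are (1S,2S) with H1 and H2 on the same face (cis fusion). C7/C8/C11 are (7S,8R,11S): the C7 carbinol adjoins the fully substituted peroxy carbon C8, and the macrocycle leaves the dioxane cis at C8 and C11. The peroxide is reduced by phosphines, hydrides and low-valent metals. The methylene lactone is a Michael acceptor, and through C2–C3=C4 it is also an allylic ester that can ionise. The real difficulty is order: the ring must be closed, oxygen placed on C7, C8 and C11 among three similar trisubstituted olefins, and the O–O bond made only after every reducing or organometallic step. The key step exploits the lactone ring: removing C16 as CO leaves a C2 hydroxyl and a C1 ethynyl group (C15≡C17). Their erythro relationship is what anti opening of one trans-epoxide by an acetylide delivers.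

## Logic of the disconnections

**32 ⇒ 31.** The acetyl–O7 bond is cut. Acylation comes last because only then is no free hydroperoxide present to be acylated first. The forward step must acylate a hindered secondary alcohol next to C8 without disturbing the peroxide or the methylene lactone.

**31 ⇒ 30.** The O–C11 bond of the dioxane is cut. C11 is allylic, so the bond can form by capture of an allyl cation, and both C11 epimers of 30 converge. This removes a ring and a stereocentre and means C11 needs no earlier control. The forward step must make the hydroperoxide, not O7, the capturing nucleophile, and the tether from C8 must select the face.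

**30 ⇒ 29 ⇒ 28.** The O11–Si bond and then the C8–OO bond are cut, folding O7 and C8 back into one epoxide. Perhydrolysis at the tertiary carbon with inversion ties the C7 and C8 configurations to a single epoxide. The silyl ether stays on during perhydrolysis so that no free allylic alcohol can direct a molybdenum-peroxo epoxidation of C12=C13. The forward step must be regiospecific for C8 and proceed with inversion.

**28 ⇒ 27.** The two C–O bonds of the epoxide are cut. C7=C8 is the only ring olefin without an allylic oxygen, so an electrophilic, reagent-controlled epoxidation can single it out. The forward step needs the L-fructose-derived enantiomer of the ketone catalyst to give the 7S,8S epoxide.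

**27 ⇒ 26 (key).** C15–C16 and C16–O2 are cut and C16 leaves as CO. The precursor carries only a terminal alkyne and a hydroxyl, and the methylene lactone never has to be built by enolate chemistry. The forward step must select the alkyne over three olefins, bond CO to C15, and leave the allylic C2–O bond alone.

**26 ⇒ 24 ⇒ 23.** Only Si–O and Si–C bonds are cut. O2 carries the labile triethylsilyl group, O11 the robust tert-butyldimethylsilyl group, and the alkyne a trimethylsilyl cap. The forward step must cleave the first and third without touching the second.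

**23 ⇒ 22.** The C11–C12 bond is cut. An aldehyde and an E-alkenyl iodide close the ring and create exactly the C11 allylic alcohol needed later. The C11 configuration is irrelevant because C11 is ionised in step 20. The forward step needs high dilution and tolerance of silyl ethers and a silylalkyne.

**22 ⇒ 21 ⇒ 20 ⇒ 18 ⇒ 16 ⇒ 14.** Two Claisen retrons are opened in turn: C9–C10 with C7=C8, then C5–C6 with C3=C4. Compounds 15 and 17 supply each isoprene unit. A chair sigmatropic transition state gives each E-trisubstituted olefin, and no allyl–allyl coupling or reductive sulfone removal is needed in the presence of the alkenyl iodide. The forward steps must give high E selectivity and spare the O2 silyl ether at 135 °C.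

**14 ⇒ 13 ⇒ 12.** Only the oxidation state of C3 and the protection of O2 change. The forward steps must oxidise the primary position and leave the secondary silyl ether in place.

**12 ⇒ 8 + 9.** The C1–C15 bond is cut. Anti opening of the epoxide at the carbon distal to the hydroxymethyl group inverts C1 and retains C2, which gives the erythro alkynol. The forward step needs attack at C1 only.

**8 ⇒ 7.** The epoxide C–O bonds are cut. An E-allylic alcohol is the ideal substrate for catalytic asymmetric epoxidation, which sets the absolute configuration of C1 and C2 in one step.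

**7 ⇒ 6 ⇒ 3 + 4, and 3 ⇒ 1.** The C2=C3 olefin is cut by a Wittig retron and the C12–I bond by hydrozirconation–iodination. This reaches two purchasable compounds. The forward steps must give the E-enoate without conjugating the skipped diene, and place iodine on the methyl-bearing carbon.

## Other disconnections considered

**Alternative 1:** The cut is C11–C12, made together with the O11–Si bond and the E-C12=C13 olefin. The precursor is ynal A1 (C11 aldehyde, methyl-capped C12≡C13 alkyne, 7S,8S-epoxide, saturated lactone). The forward step uses zerovalent nickel (for example Ni(cod)2 with an N-heterocyclic carbene) and Et3SiH: oxidative cyclisation to an oxanickelacycle, σ-bond metathesis with the silane and reductive elimination would give A2 by syn addition of H and C11 across the alkyne.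
- In its favour: the metal is catalytic, a 2-butynyl group replaces the alkenyl iodide, O11 emerges already silylated, and the epoxide can be installed on an acyclic intermediate under pure reagent control. On these points it equals or betters the ring closure chosen here, which uses stoichiometric divalent chromium, needs a hydrozirconation and a separate silylation, and epoxidises on the macrocycle.
- Against it: the endo mode (bond to the methyl-bearing alkyne carbon, 14-membered ring) must beat the exo mode (13-membered ring with an exocyclic ethylidene), and this rests on ligand control. The epoxide and the lactone must survive a nickel hydride and silane medium, which is why A2 carries a saturated lactone; the methylene must then be added late by enolate chemistry next to an epoxide or peroxide.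
- Comparison: the chosen plan builds the complete methylene lactone in one neutral step and keeps strong base away from late intermediates. Neither ring closure controls C11. The steps saved at ring closure are spent again on methylenation, so step economy is about equal.

**Alternative 2:** The cut is the O–C8 bond of the dioxane. The precursor is A3, the (11S)-hydroperoxide of the (7S,8S)-epoxide. Under mild acid the terminal hydroperoxide oxygen would attack the tertiary epoxide carbon C8 in a 6-exo mode with inversion and give A4, which is identical to 31.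
- In its favour: the closure is stereospecific at C8 and leaves the preset C11 untouched. Tertiary character and ring size reinforce each other. O7 is freed only as the ring forms, so no hydroxyl competes. In stereochemical rigour and chemoselectivity of the peroxide closure it is better than the cation capture chosen here.
- Against it: it needs a configurationally defined secondary allylic hydroperoxide at C11. Substitution at that centre competes with ionisation and SN2′ attack, and a Schenck ene reaction has uncertain regiochemistry. The hydroperoxide must also coexist with the epoxide and with the methylene lactone under conditions that are never basic.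
- Comparison: the chosen plan accepts a less rigorous, stereoconvergent closure and in return uses the C11 alcohol mixture straight from the ring closure. Setting and converting C11 would cost the alternative two or three extra steps. The two ideas are not exclusive: this alternative concerns only the end-game and could follow the same carbonylation.

**Alternative 3:** The cut is C1–C2. The precursor is the 17-membered propargyl allyl ether A5 (O between C2 and C17, C1=C15 olefin with C14 cis to C17). Lithiation at C2 (n-BuLi or a chiral lithium amide) would trigger a [2,3]-shift through a five-membered envelope transition state and give A6.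
- In its favour: one step forms the carbocycle, the C1–C2 bond and both stereocentres. A6 already carries every lactone carbon (C15=C17 and C16 as a protected alcohol), so no pressurised CO is needed. A 17-membered etherification is easier than a 14-membered C–C closure. In bonds and stereocentres per step it is better than the chosen key step, which creates no stereocentre.
- Against it: the absolute configuration would rest on a chiral base, which is less dependable than asymmetric epoxidation followed by anti opening. The relative configuration depends on the usual Z-to-syn correlation holding inside a macrocyclic transition state. A6 still lacks the C3=C4 methyl olefin (trans-hydroalumination with NaAlH2(OCH2CH2OMe)2, iodination and methyl cuprate coupling), the C16 oxidation and lactonisation, and any oxygen at C11. Its olefin sits at C11=C12 and would have to be transposed to C12=C13 with oxygenation at C11.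
- Comparison: the chosen key product 27 is five steps from the target, whereas A6 would need clearly more, so the chosen plan is better in step economy after the key step.

Key step: step 16

Remark: locants follow cembrane numbering (C15 = lactone α-carbon, C16 = carbonyl, C17 = methylene). C11 is carried as a mixture of epimers from step 13 to step 19 on purpose, because it is ionised in step 20.

## Route

Step 1
Reactants: 1 pent-3-yn-1-ol
Product: 3 (3E)-4-iodopent-3-en-1-ol, via alkenylzirconocene alkoxide 2 (not isolated)
Conditions: Cp2Zr(H)Cl (2.3 equiv), THF, 23 → 40 °C; I2, 0 °C; 1 M HCl work-up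
Reagents that add atoms: iodine, [I][I]
Why: Syn hydrozirconation of the internal alkyne, equilibrated with excess hydride, should place zirconium on the methyl-bearing carbon distal to the zirconium alkoxide. Iodinolysis with retention then gives the E-alkenyl iodide that becomes C12(C20)=C13–C14.

Step 2
Reactants: 3 (3E)-4-iodopent-3-en-1-ol; 4 ethyl (triphenylphosphoranylidene)acetate
Product: 6 ethyl (2E,5E)-6-iodohepta-2,5-dienoate, via (3E)-4-iodopent-3-enal 5 (not isolated)
Conditions: Dess–Martin periodinane, NaHCO3, CH2Cl2, 0 °C; then 4, 0 → 23 °C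
Reagents that add atoms: none
Why: Dess–Martin oxidation gives the β,γ-unsaturated aldehyde. The stabilised ylide traps it in the same flask by an E-selective Wittig olefination before the double bond can move into conjugation.

Step 3
Reactants: 6 ethyl (2E,5E)-6-iodohepta-2,5-dienoate
Product: 7 (2E,5E)-6-iodohepta-2,5-dien-1-ol
Conditions: i-Bu2AlH (2.2 equiv), CH2Cl2, −78 °C
Reagents that add atoms: none
Why: 1,2-Reduction of the enoate by i-Bu2AlH at low temperature should leave the alkenyl iodide and the skipped diene untouched.

Step 4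
Reactants: 7 (2E,5E)-6-iodohepta-2,5-dien-1-ol
Product: 8 [(2S,3S)-3-[(2E)-3-iodobut-2-en-1-yl]oxiran-2-yl]methanol
Conditions: Ti(O-i-Pr)4 (10 mol%), L-(+)-diethyl tartrate (12 mol%), t-BuOOH, 4 Å MS, CH2Cl2, −20 °C
Reagents that add atoms: tert-butyl hydroperoxide, CC(C)(C)OO
Why: Sharpless asymmetric epoxidation: with L-(+)-tartrate the E-allylic alcohol should give the (2S,3S)-epoxy alcohol, which sets the future C2 directly and C1 after inversion. The iodo-olefin has no directing hydroxyl and is electron-poor.

Step 5
Reactants: 8 [(2S,3S)-3-[(2E)-3-iodobut-2-en-1-yl]oxiran-2-yl]methanol; 9 ethynyl(trimethyl)silane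
Product: 12 (2R,3S,5E)-6-iodo-3-[(trimethylsilyl)ethynyl]hept-5-ene-1,2-diol, via lithium (trimethylsilyl)acetylide 10 (not isolated), via diethyl(trimethylsilylethynyl)aluminium 11 (not isolated)
Conditions: 9, n-BuLi, toluene, −78 → 0 °C; Et2AlCl, 0 °C; then 8, 0 → 23 °C
Reagents that add atoms: none
Why: Alkynylalane opening of a 2,3-epoxy alcohol: the aluminium alkoxide delivers the alkynyl group to the distal epoxide carbon (future C1) with inversion while C2 is retained. The product is the erythro 1,2-diol, that is (1S,2R) in cembrane numbering.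

Step 6
Reactants: 12 (2R,3S,5E)-6-iodo-3-[(trimethylsilyl)ethynyl]hept-5-ene-1,2-diol
Product: 13 (2R,3S,5E)-6-iodo-1,2-bis(triethylsilyloxy)-3-[(trimethylsilyl)ethynyl]hept-5-ene
Conditions: Et3SiCl, imidazole, DMAP (cat.), CH2Cl2, 0 → 23 °C
Reagents that add atoms: chlorotriethylsilane, CC[Si](Cl)(CC)CC
Why: Routine silylation of both hydroxyls prepares the selective oxidation of the primary position in the next step.

Step 7
Reactants: 13 (2R,3S,5E)-6-iodo-1,2-bis(triethylsilyloxy)-3-[(trimethylsilyl)ethynyl]hept-5-ene
Product: 14 (2R,3S,5E)-6-iodo-2-(triethylsilyloxy)-3-[(trimethylsilyl)ethynyl]hept-5-enal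
Conditions: (COCl)2, DMSO, CH2Cl2, −78 → −30 °C; Et3N, −78 → 0 °C
Reagents that add atoms: none
Why: Under Swern conditions a primary triethylsilyl ether is cleaved by the chlorosulfonium salt and oxidised directly to the aldehyde, while the hindered secondary silyl ether persists. The α-silyloxy aldehyde is used at once to avoid epimerisation at C2.

Step 8
Reactants: 14 (2R,3S,5E)-6-iodo-2-(triethylsilyloxy)-3-[(trimethylsilyl)ethynyl]hept-5-enal; 15 isopropenylmagnesium bromide
Product: 16 (3RS,4R,5S,7E)-8-iodo-2-methyl-4-(triethylsilyloxy)-5-[(trimethylsilyl)ethynyl]nona-1,7-dien-3-ol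
Conditions: THF, −78 °C; aq. NH4Cl at −78 °C
Reagents that add atoms: none
Why: Grignard addition to the aldehyde; the new carbinol centre (C3) is destroyed in step 9, so its configuration does not matter. The cold quench limits 1,2-silyl migration in the magnesium alkoxide.

Step 9
Reactants: 16 (3RS,4R,5S,7E)-8-iodo-2-methyl-4-(triethylsilyloxy)-5-[(trimethylsilyl)ethynyl]nona-1,7-dien-3-ol; 17 triethyl orthoacetate
Product: 18 ethyl (4E,6S,7S,9E)-10-iodo-4-methyl-6-(triethylsilyloxy)-7-[(trimethylsilyl)ethynyl]undeca-4,9-dienoate
Conditions: 17 (excess), EtCO2H (cat.), 135 °C, EtOH distilled off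
Reagents that add atoms: none
Why: Johnson–Claisen rearrangement: the ketene acetal rearranges through a chair with the bulky C2-bearing substituent equatorial. This should give the E-C3=C4 olefin and the C5–C6 bond; C1 and C2 are spectators.

Step 10
Reactants: 18 ethyl (4E,6S,7S,9E)-10-iodo-4-methyl-6-(triethylsilyloxy)-7-[(trimethylsilyl)ethynyl]undeca-4,9-dienoate; 15 isopropenylmagnesium bromide
Product: 20 (3RS,6E,8S,9S,11E)-12-iodo-2,6-dimethyl-8-(triethylsilyloxy)-9-[(trimethylsilyl)ethynyl]trideca-1,6,11-trien-3-ol, via undeca-4,9-dienal 19 (not isolated)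
Conditions: i-Bu2AlH (1.05 equiv), CH2Cl2, −78 °C; then 15, THF, −78 → 0 °C
Reagents that add atoms: none
Why: Partial reduction stops at the aluminium hemiacetal, which collapses to the aldehyde as the Grignard reagent is added. This one-flask reduction–addition avoids isolating the aldehyde; the new carbinol (C7) is again destroyed in the next step.

Step 11
Reactants: 20 (3RS,6E,8S,9S,11E)-12-iodo-2,6-dimethyl-8-(triethylsilyloxy)-9-[(trimethylsilyl)ethynyl]trideca-1,6,11-trien-3-ol; 17 triethyl orthoacetate
Product: 21 ethyl (4E,8E,10S,11S,13E)-14-iodo-4,8-dimethyl-10-(triethylsilyloxy)-11-[(trimethylsilyl)ethynyl]pentadeca-4,8,13-trienoate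
Conditions: 17 (excess), EtCO2H (cat.), 135 °C, EtOH distilled off
Reagents that add atoms: none
Why: A second Johnson–Claisen rearrangement should give the E-C7=C8 olefin and the C9–C10 bond and place the ester carbon at C11.

Step 12
Reactants: 21 ethyl (4E,8E,10S,11S,13E)-14-iodo-4,8-dimethyl-10-(triethylsilyloxy)-11-[(trimethylsilyl)ethynyl]pentadeca-4,8,13-trienoate
Product: 22 (4E,8E,10S,11S,13E)-14-iodo-4,8-dimethyl-10-(triethylsilyloxy)-11-[(trimethylsilyl)ethynyl]pentadeca-4,8,13-trienal
Conditions: i-Bu2AlH (1.05 equiv), CH2Cl2, −78 °C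
Reagents that add atoms: none
Why: Low-temperature partial reduction of the ester gives the C11 aldehyde; silyl ethers, silylalkyne and alkenyl iodide are inert to i-Bu2AlH at −78 °C.

Step 13
Reactants: 22 (4E,8E,10S,11S,13E)-14-iodo-4,8-dimethyl-10-(triethylsilyloxy)-11-[(trimethylsilyl)ethynyl]pentadeca-4,8,13-trienal
Product: 23 (1S,2S,3E,7E,11RS,12E)-2-(triethylsilyloxy)-1-[(trimethylsilyl)ethynyl]-4,8,12-trimethylcyclotetradeca-3,7,12-trien-11-ol
Conditions: CrCl2 (8 equiv), NiCl2 (2 mol%), DMSO–THF, 23 °C, slow addition to 2 mM
Reagents that add atoms: none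
Why: Nozaki–Hiyama–Kishi macrocyclisation: nickel inserts into the C12–I bond, the alkenyl group passes to chromium and adds to the C11 aldehyde with retention of the E geometry. The C11 epimers are both carried on because C11 is ionised in step 20.

Step 14
Reactants: 23 (1S,2S,3E,7E,11RS,12E)-2-(triethylsilyloxy)-1-[(trimethylsilyl)ethynyl]-4,8,12-trimethylcyclotetradeca-3,7,12-trien-11-ol
Product: 24 (1S,2S,3E,7E,11RS,12E)-11-(tert-butyldimethylsilyloxy)-2-(triethylsilyloxy)-1-[(trimethylsilyl)ethynyl]-4,8,12-trimethylcyclotetradeca-3,7,12-triene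
Conditions: TBSOTf, 2,6-lutidine, CH2Cl2, −78 → 0 °C
Reagents that add atoms: tert-butyldimethylsilyl trifluoromethanesulfonate, CC(C)(C)[Si](C)(C)OS(=O)(=O)C(F)(F)F
Why: Silylation of the hindered allylic alcohol; the robust silyl ether keeps O11 out of the palladium step and shields C12=C13 in the epoxidation and perhydrolysis.

Step 15
Reactants: 24 (1S,2S,3E,7E,11RS,12E)-11-(tert-butyldimethylsilyloxy)-2-(triethylsilyloxy)-1-[(trimethylsilyl)ethynyl]-4,8,12-trimethylcyclotetradeca-3,7,12-triene
Product: 26 (1S,2S,3E,7E,11RS,12E)-11-(tert-butyldimethylsilyloxy)-1-ethynyl-4,8,12-trimethylcyclotetradeca-3,7,12-trien-2-ol, via 2-hydroxy silylalkyne 25 (not isolated)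
Conditions: PPTS (cat.), MeOH–CH2Cl2, 0 → 23 °C; then K2CO3, 23 °C
Reagents that add atoms: none
Why: Mild acid methanolysis removes the triethylsilyl ether far faster than the tert-butyldimethylsilyl ether. Carbonate in methanol then cleaves the alkynyl C–Si bond without touching either O–Si bond.

Step 16
Reactants: 26 (1S,2S,3E,7E,11RS,12E)-11-(tert-butyldimethylsilyloxy)-1-ethynyl-4,8,12-trimethylcyclotetradeca-3,7,12-trien-2-ol
Product: 27 (1S,2S,11RS)-11-(tert-butyldimethylsilyloxy)cembra-3E,7E,12E,15(17)-tetraen-16,2-olide
Conditions: Pd(dba)2 (5 mol%), dppb (6 mol%), CO (20 atm), DME, 90 °C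
Reagents that add atoms: carbon monoxide, [C-]#[O+]
Why: This is the palladium-catalysed cyclocarbonylation of a 3-butyn-1-ol, a known route to α-methylene-γ-butyrolactones. Under CO the zerovalent palladium–diphosphine complex engages the C2 hydroxyl to give a palladium alkoxycarbonyl (O2–C16(=O)–Pd); alternatively a palladium hydride adds across the alkyne with palladium on C15 and CO then inserts, and both pathways lead to the same connectivity. In the alkoxycarbonyl pathway the tethered alkyne inserts syn into the Pd–C16 bond, forming C15–C16 in a 5-exo-dig closure (ring atoms O, C16, C15, C1, C2) and leaving palladium on C17; protonolysis of that alkenyl–palladium bond releases the exocyclic C15=C17 methylene and regenerates the catalyst. Two skeletal bonds (C15–C16 and C16–O2) and one ring are formed and no stereocentre is created; no bond to C1 or C2 is broken, so the cis fusion set in steps 4 and 5 is carried over unchanged. The step needs chemoselectivity for the terminal alkyne over three trisubstituted olefins, regioselectivity for C15 over C17, and five- rather than six-membered closure. All three follow from the two-atom tether between O2 and C15, which makes only the 5-exo mode accessible, and from the reluctance of trisubstituted olefins to insert. The C11 silyl ether keeps the second allylic oxygen out of alkoxycarbonylation. Moderate temperature and CO pressure are chosen so that carbonyl-ligated palladium does not ionise the allylic C2–O bond of the product.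

Step 17
Reactants: 27 (1S,2S,11RS)-11-(tert-butyldimethylsilyloxy)cembra-3E,7E,12E,15(17)-tetraen-16,2-olide
Product: 28 (1S,2S,7S,8S,11RS)-11-(tert-butyldimethylsilyloxy)-7,8-epoxycembra-3E,12E,15(17)-trien-16,2-olide
Conditions: L-fructose-derived Shi ketone (1,2:4,5-di-O-isopropylidene-β-L-erythro-2,3-hexodiulo-2,6-pyranose, 30 mol%), KHSO5 (as 2KHSO5·KHSO4·K2SO4), K2CO3, Bu4NHSO4, Na2B4O7 buffer (pH ≈ 9.3), MeCN–CH2(OMe)2–H2O, −5 °C
Reagents that add atoms: potassium peroxymonosulfate, [K+].[O-]S(=O)(=O)OO
Why: Shi epoxidation: the chiral dioxirane transfers oxygen through a spiro transition state, and the L-fructose-derived ketone should give the (7S,8S)-epoxide (the D-series gives R,R on E-trisubstituted olefins). C7=C8 is the only ring olefin not deactivated by an allylic oxygen; C3=C4, C12=C13 and the enoate are electron-poorer or shielded by the silyl group.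

Step 18
Reactants: 28 (1S,2S,7S,8S,11RS)-11-(tert-butyldimethylsilyloxy)-7,8-epoxycembra-3E,12E,15(17)-trien-16,2-olide
Product: 29 (1S,2S,7S,8R,11RS)-11-(tert-butyldimethylsilyloxy)-8-hydroperoxy-7-hydroxycembra-3E,12E,15(17)-trien-16,2-olide
Conditions: H2O2 (anhydrous, in Et2O, excess), H3PMo12O40 (2 mol%), Et2O, 0 → 23 °C
Reagents that add atoms: hydrogen peroxide, OO
Why: Acid-catalysed perhydrolysis of a trisubstituted epoxide: H2O2 attacks the tertiary carbon C8 from the face opposite the epoxide oxygen. Inversion at C8 gives 8R, and C7 keeps its oxygen and stays 7S; the medium is not basic, so the methylene lactone is safe.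

Step 19
Reactants: 29 (1S,2S,7S,8R,11RS)-11-(tert-butyldimethylsilyloxy)-8-hydroperoxy-7-hydroxycembra-3E,12E,15(17)-trien-16,2-olide
Product: 30 (1S,2S,7S,8R,11RS)-8-hydroperoxy-7,11-dihydroxycembra-3E,12E,15(17)-trien-16,2-olide
Conditions: HF·pyridine, pyridine, THF, 0 → 23 °C
Reagents that add atoms: none
Why: Fluoride cleaves the Si–O bond under weakly acidic conditions, so no peroxide anion is formed that could add to the methylene lactone.

Step 20
Reactants: 30 (1S,2S,7S,8R,11RS)-8-hydroperoxy-7,11-dihydroxycembra-3E,12E,15(17)-trien-16,2-olide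
Product: 31 (1S,2S,7S,8R,11S)-8,11-epidioxy-7-hydroxycembra-3E,12E,15(17)-trien-16,2-olide
Conditions: Re2O7 (5 mol%), CH2Cl2, 0 °C
Reagents that add atoms: none
Why: Re2O7 turns the C11 allylic alcohol into a perrhenate ester that ionises to the C11–C13 allyl cation, and the terminal oxygen of the C8 hydroperoxide captures C11 in a six-membered closure; this is the cationic, acid-mediated cyclisation of a hydroxy hydroperoxide to a 1,2-dioxane, and both C11 epimers of 30 give the same cation. C11 is set under control of C8 and the macrocycle: only the cis-bridged dioxane lets C9–C10 sit at a gauche–gauche corner of the 14-membered ring, and reversible ionisation of the allylic peroxide should funnel material to this 11S isomer.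

Step 21
Reactants: 31 (1S,2S,7S,8R,11S)-8,11-epidioxy-7-hydroxycembra-3E,12E,15(17)-trien-16,2-olide
Product: 32 (1S,2S,7S,8R,11S)-7-acetoxy-8,11-epidioxycembra-3E,12E,15(17)-trien-16,2-olide
Conditions: Ac2O, pyridine, DMAP (cat.), CH2Cl2, 0 °C
Reagents that add atoms: acetic anhydride, CC(=O)OC(C)=O
Why: Nucleophile-catalysed acylation of the only remaining hydroxyl; dialkyl peroxides tolerate these conditions, and the low temperature and catalytic DMAP limit amine addition to the methylene lactone.

## Compound list

1 | pent-3-yn-1-ol | CC#CCCO | starting material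
2 | alkenylzirconocene alkoxide from 1 (Cp2ZrCl on C4 and on O) | C(/C=C(C)/[Zr](Cl)(C1C=CC=C1)C1C=CC=C1)CO[Zr](Cl)(C1C=CC=C1)C1C=CC=C1 | intermediate
3 | (3E)-4-iodopent-3-en-1-ol | OCC/C=C(C)/I | intermediate
4 | ethyl (triphenylphosphoranylidene)acetate | CCOC(=O)C=P(c1ccccc1)(c1ccccc1)c1ccccc1 | starting material
5 | (3E)-4-iodopent-3-enal | O=CC/C=C(C)/I | intermediate
6 | ethyl (2E,5E)-6-iodohepta-2,5-dienoate | CCOC(=O)/C=C/C/C=C(C)/I | intermediate
7 | (2E,5E)-6-iodohepta-2,5-dien-1-ol | OC/C=C/C/C=C(C)/I | intermediate
8 | [(2S,3S)-3-[(2E)-3-iodobut-2-en-1-yl]oxiran-2-yl]methanol | OC[C@@H]1O[C@H]1C/C=C(C)/I | intermediate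
9 | ethynyl(trimethyl)silane | C#C[Si](C)(C)C | starting material
10 | lithium (trimethylsilyl)acetylide | [Li]C#C[Si](C)(C)C | intermediate
11 | diethyl(trimethylsilylethynyl)aluminium | CC[Al](CC)C#C[Si](C)(C)C | intermediate
12 | (2R,3S,5E)-6-iodo-3-[(trimethylsilyl)ethynyl]hept-5-ene-1,2-diol | OC[C@H](O)[C@H](C#C[Si](C)(C)C)C/C=C(C)/I | intermediate
13 | (2R,3S,5E)-6-iodo-1,2-bis(triethylsilyloxy)-3-[(trimethylsilyl)ethynyl]hept-5-ene | CC[Si](CC)(CC)OC[C@H](O[Si](CC)(CC)CC)[C@H](C#C[Si](C)(C)C)C/C=C(C)/I | intermediate
14 | (2R,3S,5E)-6-iodo-2-(triethylsilyloxy)-3-[(trimethylsilyl)ethynyl]hept-5-enal | O=C[C@H](O[Si](CC)(CC)CC)[C@H](C#C[Si](C)(C)C)C/C=C(C)/I | intermediate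
15 | isopropenylmagnesium bromide | CC(=C)[Mg]Br | starting material
16 | (3RS,4R,5S,7E)-8-iodo-2-methyl-4-(triethylsilyloxy)-5-[(trimethylsilyl)ethynyl]nona-1,7-dien-3-ol | C=C(C)C(O)[C@H](O[Si](CC)(CC)CC)[C@H](C#C[Si](C)(C)C)C/C=C(C)/I | intermediate
17 | triethyl orthoacetate | CCOC(C)(OCC)OCC | starting material
18 | ethyl (4E,6S,7S,9E)-10-iodo-4-methyl-6-(triethylsilyloxy)-7-[(trimethylsilyl)ethynyl]undeca-4,9-dienoate | CCOC(=O)CC/C(C)=C/[C@H](O[Si](CC)(CC)CC)[C@H](C#C[Si](C)(C)C)C/C=C(C)/I | intermediate
19 | (4E,6S,7S,9E)-10-iodo-4-methyl-6-(triethylsilyloxy)-7-[(trimethylsilyl)ethynyl]undeca-4,9-dienal | O=CCC/C(C)=C/[C@H](O[Si](CC)(CC)CC)[C@H](C#C[Si](C)(C)C)C/C=C(C)/I | intermediate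
20 | (3RS,6E,8S,9S,11E)-12-iodo-2,6-dimethyl-8-(triethylsilyloxy)-9-[(trimethylsilyl)ethynyl]trideca-1,6,11-trien-3-ol | C=C(C)C(O)CC/C(C)=C/[C@H](O[Si](CC)(CC)CC)[C@H](C#C[Si](C)(C)C)C/C=C(C)/I | intermediate
21 | ethyl (4E,8E,10S,11S,13E)-14-iodo-4,8-dimethyl-10-(triethylsilyloxy)-11-[(trimethylsilyl)ethynyl]pentadeca-4,8,13-trienoate | CCOC(=O)CC/C(C)=C/CC/C(C)=C/[C@H](O[Si](CC)(CC)CC)[C@H](C#C[Si](C)(C)C)C/C=C(C)/I | intermediate
22 | (4E,8E,10S,11S,13E)-14-iodo-4,8-dimethyl-10-(triethylsilyloxy)-11-[(trimethylsilyl)ethynyl]pentadeca-4,8,13-trienal | O=CCC/C(C)=C/CC/C(C)=C/[C@H](O[Si](CC)(CC)CC)[C@H](C#C[Si](C)(C)C)C/C=C(C)/I | intermediate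
23 | (1S,2S,3E,7E,11RS,12E)-2-(triethylsilyloxy)-1-[(trimethylsilyl)ethynyl]-4,8,12-trimethylcyclotetradeca-3,7,12-trien-11-ol | C[Si](C)(C)C#C[C@@H]1C/C=C(C)/C(O)CC/C(C)=C/CC/C(C)=C/[C@@H]1O[Si](CC)(CC)CC | intermediate
24 | (1S,2S,3E,7E,11RS,12E)-11-(tert-butyldimethylsilyloxy)-2-(triethylsilyloxy)-1-[(trimethylsilyl)ethynyl]-4,8,12-trimethylcyclotetradeca-3,7,12-triene | C[Si](C)(C)C#C[C@@H]1C/C=C(C)/C(O[Si](C)(C)C(C)(C)C)CC/C(C)=C/CC/C(C)=C/[C@@H]1O[Si](CC)(CC)CC | intermediate
25 | (1S,2S,3E,7E,11RS,12E)-11-(tert-butyldimethylsilyloxy)-1-[(trimethylsilyl)ethynyl]-4,8,12-trimethylcyclotetradeca-3,7,12-trien-2-ol | C[Si](C)(C)C#C[C@@H]1C/C=C(C)/C(O[Si](C)(C)C(C)(C)C)CC/C(C)=C/CC/C(C)=C/[C@@H]1O | intermediate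
26 | (1S,2S,3E,7E,11RS,12E)-11-(tert-butyldimethylsilyloxy)-1-ethynyl-4,8,12-trimethylcyclotetradeca-3,7,12-trien-2-ol | C#C[C@@H]1C/C=C(C)/C(O[Si](C)(C)C(C)(C)C)CC/C(C)=C/CC/C(C)=C/[C@@H]1O | intermediate
27 | (1S,2S,11RS)-11-(tert-butyldimethylsilyloxy)cembra-3E,7E,12E,15(17)-tetraen-16,2-olide | C=C1C(=O)O[C@H]2/C=C(\C)CC/C=C(\C)CCC(O[Si](C)(C)C(C)(C)C)/C(C)=C/C[C@@H]12 | intermediate
28 | (1S,2S,7S,8S,11RS)-11-(tert-butyldimethylsilyloxy)-7,8-epoxycembra-3E,12E,15(17)-trien-16,2-olide | C=C1C(=O)O[C@H]2/C=C(\C)CC[C@@H]3O[C@@]3(C)CCC(O[Si](C)(C)C(C)(C)C)/C(C)=C/C[C@@H]12 | intermediate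
29 | (1S,2S,7S,8R,11RS)-11-(tert-butyldimethylsilyloxy)-8-hydroperoxy-7-hydroxycembra-3E,12E,15(17)-trien-16,2-olide | C=C1C(=O)O[C@H]2/C=C(\C)CC[C@H](O)[C@@](OO)(C)CCC(O[Si](C)(C)C(C)(C)C)/C(C)=C/C[C@@H]12 | intermediate
30 | (1S,2S,7S,8R,11RS)-8-hydroperoxy-7,11-dihydroxycembra-3E,12E,15(17)-trien-16,2-olide | C=C1C(=O)O[C@H]2/C=C(\C)CC[C@H](O)[C@@](OO)(C)CCC(O)/C(C)=C/C[C@@H]12 | intermediate
31 | (1S,2S,7S,8R,11S)-8,11-epidioxy-7-hydroxycembra-3E,12E,15(17)-trien-16,2-olide | C=C1C(=O)O[C@H]2/C=C(\C)CC[C@H](O)[C@@]3(C)CC[C@H](OO3)/C(C)=C/C[C@@H]12 | intermediate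
32 | (1S,2S,7S,8R,11S)-7-acetoxy-8,11-epidioxycembra-3E,12E,15(17)-trien-16,2-olide | C=C1C(=O)O[C@H]2/C=C(\C)CC[C@H](OC(C)=O)[C@@]3(C)CC[C@H](OO3)/C(C)=C/C[C@@H]12 | target

## Step count and least certain steps

Total step count: 21. Longest linear sequence: 21 steps from 1 (the route is linear; 4, 9, 15 and 17 are purchased).

**Step 16 (key step).** The most likely failure is ionisation of the allylic C2–O bond by zerovalent palladium at the temperature the hindered macrocyclic alkyne needs, either in the alcohol or, after ring closure, in the lactone acting as an allylic ester. That would scramble C2 or lead to a diene. The fallback sets out from 26 and avoids palladium and CO. Hydroboration of the terminal alkyne with dicyclohexylborane and oxidation with NaBO3·4H2O would give the C17 aldehyde, which closes onto O2 as the cis-fused lactol F1. Oxidation with Ag2CO3 on Celite would give the saturated cis-fused γ-lactone F2. Enolisation with LiN(SiMe3)2 and reaction with CH2=NMe2+ I− would give the α-(dimethylaminomethyl) lactone F3. Quaternisation with MeI and elimination with NaHCO3 would return to the route at 27. Here the carbonyl carbon is the former alkyne terminus and the methylene carbon comes from the iminium salt.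

**Step 20.** The most likely failure is capture of the allyl cation by the free C7 hydroxyl (a six-membered ether between C7 and C11) in competition with the hydroperoxide, helped by acid-induced Hock-type fragmentation of the β-hydroxy hydroperoxide. The fallback sets out from 29 and removes the competing hydroxyl before any cation is made. Silylation of the more acidic hydroperoxide with Et3SiCl and imidazole at −20 °C would give the triethylsilyl peroxide F4. Acetylation of O7 (Ac2O, DMAP) would give the acetate F5. HF·pyridine would remove both silyl groups to give the 7-acetoxy-8-hydroperoxy-11-ol F6. Re2O7 closure would then give 32 directly.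

**Step 17.** The most likely failure is insufficient site or facial selectivity, because the conformation of the macrocycle may expose C12=C13 or C3=C4, or may oppose the catalyst on the C7=C8 face. The fallback sets out from 21 and epoxidises before ring closure, where only reagent control operates and C7=C8 is the sole unhindered, electron-rich olefin. The same Shi conditions would give the acyclic (7S,8S)-epoxy ester F7. i-Bu2AlH at −78 °C would give the epoxy aldehyde F8. Nozaki–Hiyama–Kishi closure would give the macrocyclic epoxy alcohol F9. TBSCl with imidazole (no Lewis acidic triflate) would give the silyl ether F10. PPTS in methanol at 0 °C followed by K2CO3 would give the epoxy alkynol F11. The carbonylation of step 16 would then return to the route at 28.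

**Step 9.** The most likely failure is loss or migration of the C2 triethylsilyl group under hot, weakly acidic conditions (or already in the magnesium alkoxide of step 8), which would divert the orthoester exchange. The fallback sets out from 14 and builds C3=C4 without heat or acid. Horner–Wadsworth–Emmons olefination with triethyl 2-phosphonopropionate (LiCl, DBU, MeCN) would give the E-enoate F12. i-Bu2AlH would give the allylic alcohol F13. CBr4 and PPh3 would give the allylic bromide F14. Alkylation of the lithium enolate of ethyl acetate (LiN(i-Pr)2, THF–DMPU, −78 °C) would return to the route at 18.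

## Further compounds

F1 | step 16 | cis-fused γ-lactol (O2–C17H(OH)–C15H2–C1) of the 11-silyloxy 3E,7E,12E-triene | OC1C[C@@H]2C/C=C(C)/C(O[Si](C)(C)C(C)(C)C)CC/C(C)=C/CC/C(C)=C/[C@@H]2O1
F2 | step 16 | saturated cis-fused γ-lactone of the 11-silyloxy 3E,7E,12E-triene | O=C1C[C@@H]2C/C=C(C)/C(O[Si](C)(C)C(C)(C)C)CC/C(C)=C/CC/C(C)=C/[C@@H]2O1
F3 | step 16 | α-(dimethylaminomethyl) cis-fused γ-lactone (Mannich base) | CN(C)CC1C(=O)O[C@H]2/C=C(\C)CC/C=C(\C)CCC(O[Si](C)(C)C(C)(C)C)/C(C)=C/C[C@@H]12
F4 | step 20 | 8-(triethylsilylperoxy)-7-hydroxy-11-(tert-butyldimethylsilyloxy) lactone | C=C1C(=O)O[C@H]2/C=C(\C)CC[C@H](O)[C@@](OO[Si](CC)(CC)CC)(C)CCC(O[Si](C)(C)C(C)(C)C)/C(C)=C/C[C@@H]12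
F5 | step 20 | 7-acetoxy-8-(triethylsilylperoxy)-11-(tert-butyldimethylsilyloxy) lactone | C=C1C(=O)O[C@H]2/C=C(\C)CC[C@H](OC(C)=O)[C@@](OO[Si](CC)(CC)CC)(C)CCC(O[Si](C)(C)C(C)(C)C)/C(C)=C/C[C@@H]12
F6 | step 20 | 7-acetoxy-8-hydroperoxy-11-hydroxy lactone | C=C1C(=O)O[C@H]2/C=C(\C)CC[C@H](OC(C)=O)[C@@](OO)(C)CCC(O)/C(C)=C/C[C@@H]12
F7 | step 17 | acyclic (7S,8S)-epoxy ethyl ester (epoxide of 21 at the central olefin) | CCOC(=O)CC[C@]1(C)O[C@H]1CC/C(C)=C/[C@H](O[Si](CC)(CC)CC)[C@H](C#C[Si](C)(C)C)C/C=C(C)/I
F8 | step 17 | acyclic (7S,8S)-epoxy aldehyde | O=CCC[C@]1(C)O[C@H]1CC/C(C)=C/[C@H](O[Si](CC)(CC)CC)[C@H](C#C[Si](C)(C)C)C/C=C(C)/I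
F9 | step 17 | macrocyclic (7S,8S)-epoxy C11 alcohol with O2 triethylsilyl ether and silylalkyne | C[Si](C)(C)C#C[C@@H]1C/C=C(C)/C(O)CC[C@]2(C)O[C@H]2CC/C(C)=C/[C@@H]1O[Si](CC)(CC)CC
F10 | step 17 | macrocyclic (7S,8S)-epoxide with O11 tert-butyldimethylsilyl ether, O2 triethylsilyl ether and silylalkyne | C[Si](C)(C)C#C[C@@H]1C/C=C(C)/C(O[Si](C)(C)C(C)(C)C)CC[C@]2(C)O[C@H]2CC/C(C)=C/[C@@H]1O[Si](CC)(CC)CC
F11 | step 17 | macrocyclic (7S,8S)-epoxy 1-ethynyl-2-ol with O11 tert-butyldimethylsilyl ether | C#C[C@@H]1C/C=C(C)/C(O[Si](C)(C)C(C)(C)C)CC[C@]2(C)O[C@H]2CC/C(C)=C/[C@@H]1O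
F12 | step 9 | ethyl (2E,4S,5S,7E)-8-iodo-2-methyl-4-(triethylsilyloxy)-5-[(trimethylsilyl)ethynyl]nona-2,7-dienoate | CCOC(=O)/C(C)=C/[C@H](O[Si](CC)(CC)CC)[C@H](C#C[Si](C)(C)C)C/C=C(C)/I
F13 | step 9 | (2E,4S,5S,7E)-8-iodo-2-methyl-4-(triethylsilyloxy)-5-[(trimethylsilyl)ethynyl]nona-2,7-dien-1-ol | OC/C(C)=C/[C@H](O[Si](CC)(CC)CC)[C@H](C#C[Si](C)(C)C)C/C=C(C)/I
F14 | step 9 | (2E,4S,5S,7E)-1-bromo-8-iodo-2-methyl-4-(triethylsilyloxy)-5-[(trimethylsilyl)ethynyl]nona-2,7-diene | BrC/C(C)=C/[C@H](O[Si](CC)(CC)CC)[C@H](C#C[Si](C)(C)C)C/C=C(C)/I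
A1 | alternative 1 | acyclic ynal: C11 aldehyde, C12≡C13 methyl alkyne, (7S,8S)-epoxide, saturated cis-lactone on C1/C2 | CC#CC[C@H]1CC(=O)O[C@H]1/C=C(\C)CC[C@@H]2O[C@@]2(C)CCC=O
A2 | alternative 1 | macrocyclic C11 triethylsilyl ether with (7S,8S)-epoxide and saturated cis-lactone | C1C(=O)O[C@H]2/C=C(\C)CC[C@@H]3O[C@@]3(C)CCC(O[Si](CC)(CC)CC)/C(C)=C/C[C@@H]12
A3 | alternative 2 | (11S)-11-hydroperoxy-(7S,8S)-7,8-epoxy methylene lactone | C=C1C(=O)O[C@H]2/C=C(\C)CC[C@@H]3O[C@@]3(C)CC[C@H](OO)/C(C)=C/C[C@@H]12
A4 | alternative 2 | 7-O-deacetyl target (identical to 31) | C=C1C(=O)O[C@H]2/C=C(\C)CC[C@H](O)[C@@]3(C)CC[C@H](OO3)/C(C)=C/C[C@@H]12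
A5 | alternative 3 | 17-membered propargyl allyl ether (O between C2 and C17; C1=C15 with C14 cis to C17) | C1C#CCC/C=C(\C)CC/C=C(\C)CC/C=C(/CO[Si](C)(C)C(C)(C)C)CO1
A6 | alternative 3 | 14-membered propargylic alcohol with C1 and C2 set | O[C@H]1C#CCC/C=C(\C)CC/C=C(\C)CC[C@H]1C(=C)CO[Si](C)(C)C(C)(C)C
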